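## Retrosynthetic overview
1. The 4-pyranone is the only ring and is closed last. The disconnection is the ring O1–C6 bond: an enol oxygen adds to a bromoalkyne and Br+ is captured at C5. The bromines at C3 and C6 are installed in the same operation.
2. This leads back to an open-chain C8 1,2,4-triketone with a silyl-capped ynone end, 8-(trimethylsilyl)oct-7-yne-3,4,6-trione.
3. The ethyl ketone is cut at C(=O)–Et (Weinreb amide plus EtMgBr). The 1,3-diketone is cut at CH2–C(=O) (ynone enolate plus the bis-Weinreb amide of oxalic acid).
4. Building blocks are all catalogue items: 4-(trimethylsilyl)but-3-yn-2-one, N,N'-dimethoxy-N,N'-dimethyloxamide, EtMgBr and NBS.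

Assumption: the SMILES contains no stereocentre and no stereogenic double bond, so the target is achiral and no stereocontrol is needed.

## Route

Step 1
Reactants: 1 4-(trimethylsilyl)but-3-yn-2-one; 2 N,N'-dimethoxy-N,N'-dimethyloxamide
Product: 4 N-methoxy-N-methyl-2,4-dioxo-6-(trimethylsilyl)hex-5-ynamide, via lithium enolate 3 (not isolated)
Conditions: LiN(SiMe3)2 (2.1 equiv), THF, −78 °C; then 2 (1.3 equiv), −78 to −20 °C; 1 M HCl
Reagents that add atoms: none
Why: This is a Claisen-type C-acylation of a ketone lithium enolate with a Weinreb amide, in which 1 has a single enolisable site, the vicinal dicarbonyl of 2 is as activated as an oxalate, and the second equivalent of base turns the adduct into its diketonate and so blocks attack on the remaining amide; no stereocentre is formed.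

Step 2
Reactants: 4 N-methoxy-N-methyl-2,4-dioxo-6-(trimethylsilyl)hex-5-ynamide
Product: 6 8-(trimethylsilyl)oct-7-yne-3,4,6-trione, via magnesium hemiaminal chelate 5 (not isolated)
Conditions: EtMgBr (2.3 equiv), THF, −78 to 0 °C; cold 1 M HCl
Reagents that add atoms: ethylmagnesium bromide, CC[Mg]Br
Why: This is a Weinreb ketone synthesis in which the first equivalent of EtMgBr only deprotonates the acidic enol and masks the C2 and C4 carbonyls and the ynone as a magnesium diketonate, while the second adds to the amide carbonyl to give chelate 5, which cannot collapse before the acid quench, so over-addition is excluded and no stereocentre remains.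

Step 3
Reactants: 6 8-(trimethylsilyl)oct-7-yne-3,4,6-trione
Product: 9 3,5,6-tribromo-2-propanoyl-4H-pyran-4-one, via monobromo triketone 7 (not isolated), via bromoalkyne 8 (not isolated)
Conditions: NBS (3.2 equiv), AgNO3 (10 mol%), MeCN, 0 °C to rt, dark; H2O wash
Reagents that add atoms: N-bromosuccinimide, O=C1CCC(=O)N1Br
Why: Proposed new method: NBS first brominates the enolised C5 methylene (7), AgNO3/NBS then exchanges the alkynyl SiMe3 for Br (8), and monovalent silver π-activates the bromo-ynone so that the C4 enol oxygen attacks the bromine-bearing alkyne terminus C8 in a 6-endo-dig mode (C8 is the β-carbon of the ynone and its developing charge is stabilised by the Br lone pair, whereas 5-exo attack at C7 would be anti-Michael), after which the 5-argentio-pyranone is captured by NBS to place the third bromine, so a single C–O bond closes the only ring with all three halogens in position; the closest known reaction type is the halocyclisation (ICl, NIS, NBS) of alkynones carrying an oxygen nucleophile to 3-halochromones and 3-halo-4-pyranones, which has not been shown for 1-bromoalkynyl 1,3-diketones or for making 2,3-dihalo-4-pyranones; no stereocentre is formed.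

## Compound list
1 | 4-(trimethylsilyl)but-3-yn-2-one | CC(=O)C#C[Si](C)(C)C | starting material
2 | N,N'-dimethoxy-N,N'-dimethyloxamide | CON(C)C(=O)C(=O)N(C)OC | starting material
3 | lithium 4-(trimethylsilyl)but-1-en-3-yn-2-olate (enolate of 1) | C=C(O[Li])C#C[Si](C)(C)C | intermediate
4 | N-methoxy-N-methyl-2,4-dioxo-6-(trimethylsilyl)hex-5-ynamide (largely enolised) | CON(C)C(=O)C(=O)CC(=O)C#C[Si](C)(C)C | intermediate
5 | bis(bromomagnesium) 3-[methoxy(methyl)amino]-4-oxo-8-(trimethylsilyl)oct-5-en-7-yne-3,6-diolate (racemic at C3, centre lost on quench) | CCC(O[Mg]Br)(N(C)OC)C(=O)C=C(O[Mg]Br)C#C[Si](C)(C)C | intermediate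
6 | 8-(trimethylsilyl)oct-7-yne-3,4,6-trione (enolised between C4 and C6) | CCC(=O)C(=O)CC(=O)C#C[Si](C)(C)C | intermediate
7 | 5-bromo-8-(trimethylsilyl)oct-7-yne-3,4,6-trione (C5 labile through enolisation) | CCC(=O)C(=O)C(Br)C(=O)C#C[Si](C)(C)C | intermediate
8 | 5,8-dibromooct-7-yne-3,4,6-trione | CCC(=O)C(=O)C(Br)C(=O)C#CBr | intermediate
9 | 3,5,6-tribromo-2-propanoyl-4H-pyran-4-one (CNP0423242.0, achiral) | CCC(=O)c1oc(Br)c(Br)c(=O)c1Br | target

## Step count and risks
Total step count: 3. Longest linear sequence: 3.

**Most likely to fail: step 3 (the proposed new step).**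
- The vinyl-silver species may be protonated instead of brominated, giving the 5-H pyranone. NBS can still brominate this at C5, but slowly.
- The ring may close onto the silyl alkyne before the Si/Br exchange.
- Silver may assist loss of the activated C6–Br.

The fallback uses known chemistry, sets out from 6 and comes back at 9. Compound 6 is taken with NBS (2.05 equiv) and AgNO3 (5 mol%) in MeCN at −20 °C through 7 to 8. Br2 (1.0 equiv in CH2Cl2) is added at once, and ordinary anti-addition of bromine to the bromoalkyne gives 5,7,8,8-tetrabromooct-7-ene-3,4,6-trione F1, which is isolated. Stirring this tetrabromide with NaHCO3 in acetone at 0 °C to rt closes the ring by intramolecular addition–elimination of the enolate oxygen at the CBr2 carbon. This is the established behaviour of β,β-dihalovinyl ketones; one bromide is lost and 9 results. The terminal carbon carries two bromines, so alkene geometry is not an issue.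

**Second: step 2.**
- The Grignard reagent may add sluggishly to the anionic substrate.
- It may attack the C2 carbonyl of the diketonate instead of the amide.

The fallback sets out from 1 (through enolate 3) and comes back at 6, and no organometallic reagent meets the polycarbonyl chain. Methyl 2-oxobutanoate is ketalised with HC(OMe)3 and catalytic TsOH in MeOH to methyl 2,2-dimethoxybutanoate F2. Enolate 3 is acylated with this ester in a Claisen condensation (LiN(SiMe3)2, 2 equiv, THF, −78 °C to rt) to give 3,3-dimethoxy-8-(trimethylsilyl)oct-7-yne-4,6-dione F3. Aqueous CF3CO2H in CH2Cl2 at 0 °C removes the ketal and delivers 6.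

**Third: step 1.**
- Both amide groups of 2 may be acylated.
- The oxamide may react too slowly, leaving the ynone enolate time to self-condense.

The fallback sets out from 1 (through enolate 3) and comes back at 4. The enolate is trapped at −78 °C with diethyl oxalate in a classical oxalate Claisen condensation, using a far more electrophilic partner, to give ethyl 2,4-dioxo-6-(trimethylsilyl)hex-5-ynoate F4. Its ester is then exchanged for the Weinreb amide with MeNH(OMe)·HCl and i-PrMgCl (THF, −20 °C). The diketone is protected in situ as its magnesium enolate during this exchange, and the product is 4.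

## Further compounds
F1 | step 3 | 5,7,8,8-tetrabromooct-7-ene-3,4,6-trione | CCC(=O)C(=O)C(Br)C(=O)C(Br)=C(Br)Br
F2 | step 2 | methyl 2,2-dimethoxybutanoate | CCC(OC)(OC)C(=O)OC
F3 | step 2 | 3,3-dimethoxy-8-(trimethylsilyl)oct-7-yne-4,6-dione | CCC(OC)(OC)C(=O)CC(=O)C#C[Si](C)(C)C
F4 | step 1 | ethyl 2,4-dioxo-6-(trimethylsilyl)hex-5-ynoate | CCOC(=O)C(=O)CC(=O)C#C[Si](C)(C)C
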